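The route rests on disconnecting C2=C3 of indole A, the 5-hydroxyindole. Its C3 is bonded to C3a of the benzo ring and to ring C, the pattern of a diaryl ketone, while C2 sits between C3 and N1 like an anilide carbonyl. A single titanium-mediated reductive ketone–amide coupling therefore forms the C2–C3 bond, closes the pyrrole ring and aromatises it by removing both oxygens. Its precursor is the ethyl oxamate of a 2-amino-5-silyloxybenzophenone whose second aryl group is the tetramethoxy ring C, already carrying N-silylated 6-prenylindole B. The crowded ring C–C3 bond is thus made earlier, by acylating an aryllithium, and only indole B requires a biaryl coupling.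

Key step: step 10

Remark: the target has no stereocentre, and the two indolyl–aryl axes are taken as freely rotating at room temperature, so no stereochemical control is needed.

Step 1
Reactants: 1 5-hydroxyanthranilic acid (2-amino-5-hydroxybenzoic acid)
Product: 2 2-amino-5-hydroxy-N-methoxy-N-methylbenzamide
Conditions: MeNHOMe·HCl, EDC·HCl, HOBt, N-methylmorpholine, DMF, 0 °C → rt, N2
Reagents that add atoms: N,O-dimethylhydroxylamine hydrochloride, CNOC.Cl
Why: Carbodiimide/HOBt amide coupling should work without protection because the alpha-effect amine MeNHOMe intercepts the active ester much faster than the carbonyl-deactivated, hydrogen-bonded aniline or the phenol of a second molecule can.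

Step 2
Reactants: 2 2-amino-5-hydroxy-N-methoxy-N-methylbenzamide
Product: 3 2-amino-N-methoxy-N-methyl-5-(triisopropylsilyloxy)benzamide
Conditions: TIPSCl (1.1 equiv), imidazole (2.5 equiv), DMF, rt
Reagents that add atoms: triisopropylsilyl chloride, CC(C)[Si](Cl)(C(C)C)C(C)C
Why: Imidazole-promoted O-silylation with the bulky chlorosilane takes the phenol and leaves the weakly nucleophilic aniline free, and the aryl triisopropylsilyl ether tolerates aryllithiums, biphasic mild base and Lewis-acidic titanium and zinc chlorides.

Step 3
Reactants: 4 1,2,4,5-tetramethoxybenzene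
Product: 5 1,4-dibromo-2,3,5,6-tetramethoxybenzene
Conditions: NBS (2.2 equiv), MeCN, 0 °C → rt, dark
Reagents that add atoms: N-bromosuccinimide, O=C1CCC(=O)N1Br
Why: Electrophilic aromatic bromination can only occur at the two equivalent free positions, each activated by two ortho methoxy groups, and anhydrous NBS in acetonitrile favours nuclear substitution over oxidative demethylation to the quinone.

Step 4
Reactants: 5 1,4-dibromo-2,3,5,6-tetramethoxybenzene; 3 2-amino-N-methoxy-N-methyl-5-(triisopropylsilyloxy)benzamide
Product: 7 (2-amino-5-triisopropylsilyloxyphenyl)(4-bromo-2,3,5,6-tetramethoxyphenyl)methanone, via 4-bromo-2,3,5,6-tetramethoxyphenyllithium 6 (not isolated)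
Conditions: 5 (2.4 equiv), n-BuLi (2.3 equiv), THF, −78 °C; then 3 (1.0 equiv), −78 → 0 °C; aq NH4Cl
Reagents that add atoms: none
Why: Bromine–lithium exchange of one C–Br bond at −78 °C is followed by Weinreb ketone synthesis, in which the first equivalent of this cheap aryllithium is spent on the aniline N–H, the second adds to the amide and the chelated tetrahedral adduct blocks over-addition; making the ketone before indole B is attached keeps alkyllithium away from the doubly activated CH2 of the prenyl group and leaves a C–Br handle on ring C.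

Step 5
Reactants: 8 6-bromoindole
Product: 9 6-bromo-1-(triisopropylsilyl)indole
Conditions: NaH, TIPSCl, THF, 0 °C → rt
Reagents that add atoms: triisopropylsilyl chloride, CC(C)[Si](Cl)(C(C)C)C(C)C
Why: N-silylation of the deprotonated indole (substitution at silicon) installs a group whose bulk screens C2 and C7 in the later metalation and borylation steps and which survives tert-butyllithium at low temperature.

Step 6
Reactants: 9 6-bromo-1-(triisopropylsilyl)indole; 10 prenyl bromide (1-bromo-3-methylbut-2-ene)
Product: 12 6-(3-methylbut-2-enyl)-1-(triisopropylsilyl)indole, via 6-lithio-1-(triisopropylsilyl)indole 11 (not isolated)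
Conditions: t-BuLi (2.1 equiv), THF, −78 °C; then 10, CuBr·SMe2 (10 mol %), −78 °C → rt
Reagents that add atoms: none
Why: Bromine–lithium exchange with two equivalents of t-BuLi is faster than any deprotonation, and copper-assisted SN2 allylation of the aryllithium takes place at the unhindered CH2 terminus of prenyl bromide, which should give the linear 3-methylbut-2-enyl group and not the reverse-prenyl isomer.

Step 7
Reactants: 12 6-(3-methylbut-2-enyl)-1-(triisopropylsilyl)indole
Product: 13 6-(3-methylbut-2-enyl)-3-(4,4,5,5-tetramethyl-1,3,2-dioxaborolan-2-yl)-1-(triisopropylsilyl)indole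
Conditions: [Ir(OMe)(cod)]2 (1.5 mol %), 4,4′-di-tert-butyl-2,2′-bipyridine (3 mol %), B2pin2 (1.0 equiv), MTBE, 60 °C
Reagents that add atoms: bis(pinacolato)diboron, CC1(C)OB(OC1(C)C)B1OC(C)(C)C(C)(C)O1
Why: Iridium-catalysed aromatic C–H borylation is sterically governed, and with C2 and C7 screened by the N-silyl group and C5 and C7 by the prenyl group the boryl group should go to C3, as is known for N-triisopropylsilylindoles, while a trisubstituted alkene is inert to the catalyst.

Step 8
Reactants: 7 (2-amino-5-triisopropylsilyloxyphenyl)(4-bromo-2,3,5,6-tetramethoxyphenyl)methanone; 13 indol-3-yl pinacol boronate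
Product: 14 (2-amino-5-triisopropylsilyloxyphenyl){2,3,5,6-tetramethoxy-4-[6-(3-methylbut-2-enyl)-1-(triisopropylsilyl)indol-3-yl]phenyl}methanone
Conditions: 13 (1.4 equiv), Pd(OAc)2 (5 mol %), SPhos (10 mol %), K3PO4 (3 equiv), toluene/H2O 10:1, 90 °C, argon
Reagents that add atoms: none
Why: In this Suzuki–Miyaura coupling the para aroyl group speeds oxidative addition of zerovalent palladium into the hindered C–Br bond and the bulky, electron-rich biarylphosphine drives transmetalation and reductive elimination between two ortho methoxy groups, while the free aniline, the ketone, the alkene and both silyl groups tolerate the biphasic phosphate base.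

Step 9
Reactants: 14 aminoketone; 15 ethyl oxalyl chloride
Product: 16 ethyl N-[2-{2,3,5,6-tetramethoxy-4-[6-(3-methylbut-2-enyl)-1-(triisopropylsilyl)indol-3-yl]benzoyl}-4-(triisopropylsilyloxy)phenyl]oxamate
Conditions: 15 (1.2 equiv), pyridine (2 equiv), CH2Cl2, 0 °C → rt
Reagents that add atoms: none
Why: In this N-acylation the acid chloride end of the reagent is far more electrophilic than its ester end and reacts even with the hydrogen-bonded nitrogen of a 2-aminobenzophenone, whereas indole B, blocked at C3 and N1, is not acylated in the presence of pyridine.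

Step 10
Reactants: 16 oxamate ketone
Product: 17 ethyl 3-{2,3,5,6-tetramethoxy-4-[6-(3-methylbut-2-enyl)-1-(triisopropylsilyl)indol-3-yl]phenyl}-5-(triisopropylsilyloxy)-1H-indole-2-carboxylate
Conditions: TiCl3 (4 equiv), Zn dust (8 equiv), DME, reflux, 0.03 M, argon; filtration through silica
Reagents that add atoms: none
Why: Zinc reduces TiCl3 to low-valent titanium in the flask, and this binds the ketone and anilide oxygens and transfers electrons first to the diaryl ketone, the most easily reduced group, to give a titanium-bound ketyl or dianion at the future C3. That carbon attacks the anilide carbonyl (future C2) in a 5-exo-trig closure of the ring N1–C2–C3–C3a–C7a, and the titanium diolate so formed gives up both oxygens to the oxophilic metal, so that the C2=C3 bond and the aromatic pyrrole arise together. The closest known reaction is the Fürstner indole synthesis (intramolecular McMurry-type oxo-amide coupling), which is established for ethyl N-(2-aroylaryl)oxamates giving ethyl 3-arylindole-2-carboxylates. No stereocentre is formed. The step needs the amide and not the ester carbonyl of the oxamate to couple, which the substrate secures because only the amide carbon stands in a 1,5-relationship to the ketone carbon (the ester carbon could only close a six-membered, non-aromatic ring), and it needs cyclisation to beat intermolecular pinacol coupling, which the two ortho methoxy groups and the dilution should ensure. The trisubstituted alkene, the aryl methyl ethers, the ester and the triisopropylsilyl groups are not reduced by this reagent.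

Step 11
Reactants: 17 indole-2-carboxylate
Product: 18 5-hydroxy-3-{2,3,5,6-tetramethoxy-4-[6-(3-methylbut-2-enyl)-1H-indol-3-yl]phenyl}-1H-indole-2-carboxylic acid
Conditions: KOH (15 equiv), EtOH/THF/H2O, 70 °C, degassed, argon; then 1 M HCl to pH 3, 0 °C
Reagents that add atoms: potassium hydroxide, [K+].[OH-]
Why: Hydroxide does three jobs in one operation, namely saponification of the hindered ester and nucleophilic cleavage of the Si–O and Si–N bonds with phenoxide and indolide as leaving groups, so that no silyl group is left in an undefined state and no separate fluoride step is needed, while the prenyl group and the methyl ethers are inert to aqueous base at this temperature.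

Step 12
Reactants: 18 hydroxyindole-2-carboxylic acid
Product: 19 3-{2,3,5,6-tetramethoxy-4-[6-(3-methylbut-2-enyl)-1H-indol-3-yl]phenyl}-1H-indol-5-ol (target CNP0145408.0)
Conditions: Cu2O (10 mol %), 1,10-phenanthroline (20 mol %), NMP/quinoline 3:1, 165 °C, argon
Reagents that add atoms: none
Why: In this copper-catalysed protodecarboxylation the monovalent copper carboxylate extrudes CO2 to give a C2-cuprated indole that is protonated by further acid, a process favoured next to the ring nitrogen and by the twisted di-ortho-methoxyaryl neighbour at C3, and the basic, non-oxidising medium leaves phenol, prenyl group and methyl ethers alone.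

Compound list
1 | 5-hydroxyanthranilic acid | Nc1ccc(O)cc1C(=O)O | starting material
2 | 2-amino-5-hydroxy-N-methoxy-N-methylbenzamide | CON(C)C(=O)c1cc(O)ccc1N | intermediate
3 | 2-amino-N-methoxy-N-methyl-5-(triisopropylsilyloxy)benzamide | CON(C)C(=O)c1cc(O[Si](C(C)C)(C(C)C)C(C)C)ccc1N | intermediate
4 | 1,2,4,5-tetramethoxybenzene | COc1cc(OC)c(OC)cc1OC | starting material
5 | 1,4-dibromo-2,3,5,6-tetramethoxybenzene | COc1c(Br)c(OC)c(OC)c(Br)c1OC | intermediate
6 | 4-bromo-2,3,5,6-tetramethoxyphenyllithium (not isolated) | [Li]c1c(OC)c(OC)c(Br)c(OC)c1OC | intermediate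
7 | (2-amino-5-triisopropylsilyloxyphenyl)(4-bromo-2,3,5,6-tetramethoxyphenyl)methanone | Nc1ccc(O[Si](C(C)C)(C(C)C)C(C)C)cc1C(=O)c1c(OC)c(OC)c(Br)c(OC)c1OC | intermediate
8 | 6-bromoindole | Brc1ccc2cc[nH]c2c1 | starting material
9 | 6-bromo-1-(triisopropylsilyl)indole | CC(C)[Si](C(C)C)(C(C)C)n1ccc2ccc(Br)cc21 | intermediate
10 | prenyl bromide | CC(C)=CCBr | starting material
11 | 6-lithio-1-(triisopropylsilyl)indole (not isolated) | CC(C)[Si](C(C)C)(C(C)C)n1ccc2ccc([Li])cc21 | intermediate
12 | 6-(3-methylbut-2-enyl)-1-(triisopropylsilyl)indole | CC(C)=CCc1ccc2ccn([Si](C(C)C)(C(C)C)C(C)C)c2c1 | intermediate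
13 | 6-(3-methylbut-2-enyl)-3-(pinacolatoboryl)-1-(triisopropylsilyl)indole | CC(C)=CCc1ccc2c(B3OC(C)(C)C(C)(C)O3)cn([Si](C(C)C)(C(C)C)C(C)C)c2c1 | intermediate
14 | aminoketone carrying ring C and indole B | Nc1ccc(O[Si](C(C)C)(C(C)C)C(C)C)cc1C(=O)c1c(OC)c(OC)c(-c2cn([Si](C(C)C)(C(C)C)C(C)C)c3cc(CC=C(C)C)ccc23)c(OC)c1OC | intermediate
15 | ethyl oxalyl chloride | CCOC(=O)C(=O)Cl | starting material
16 | oxamate ketone (precursor of the key step) | CCOC(=O)C(=O)Nc1ccc(O[Si](C(C)C)(C(C)C)C(C)C)cc1C(=O)c1c(OC)c(OC)c(-c2cn([Si](C(C)C)(C(C)C)C(C)C)c3cc(CC=C(C)C)ccc23)c(OC)c1OC | intermediate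
17 | ethyl 3-aryl-5-(triisopropylsilyloxy)indole-2-carboxylate (product of the key step) | CCOC(=O)c1[nH]c2ccc(O[Si](C(C)C)(C(C)C)C(C)C)cc2c1-c1c(OC)c(OC)c(-c2cn([Si](C(C)C)(C(C)C)C(C)C)c3cc(CC=C(C)C)ccc23)c(OC)c1OC | intermediate
18 | 5-hydroxy-3-arylindole-2-carboxylic acid, fully desilylated | COc1c(OC)c(-c2c(C(=O)O)[nH]c3ccc(O)cc23)c(OC)c(OC)c1-c1c[nH]c2cc(CC=C(C)C)ccc12 | intermediate
19 | CNP0145408.0 | COc1c(OC)c(-c2c[nH]c3ccc(O)cc23)c(OC)c(OC)c1-c1c[nH]c2cc(CC=C(C)C)ccc12 | target

Total step count: 12. 

Longest linear sequence: 8 steps (steps 1, 2, 4, 8, 9, 10, 11, 12). The branch from 8 through steps 5, 6, 7 and then 8–12 is equally long.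

Steps most likely to fail

1. **Step 10.**
 - What may go wrong: the ketone is twisted out of conjugation by two ortho methoxy groups. It may take up electrons and be protonated or deoxygenated without closing the ring. The Lewis-acidic chlorides may also strip a silyl or an ortho methyl group at reflux.
 - Fallback (from 14, back at 17): the same C2–C3 bond is closed by polar instead of reductive chemistry. Aminoketone 14 is N-alkylated with ethyl bromoacetate (i-Pr2NEt, NaI, MeCN, 70 °C) to the ethyl N-arylglycinate F1. NaOEt in EtOH/THF at 0 °C to rt forms the ester enolate, which adds to the ketone to give the 3-hydroxyindoline-2-carboxylate aldol adduct F2 (racemic mixture of diastereomers, not isolated). Loss of water in the same operation aromatises it to 17.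

2. **Step 8.**
 - What may go wrong: protodeboronation of the indol-3-yl boronate may outrun the slow transmetalation at the hindered palladium centre. The aqueous base may also erode the aryl silyl ether.
 - Fallback (from 12 and 7, back at 14): C–H borylation and boron transfer under aqueous base are replaced by halogenation, metalation and an anhydrous, base-free organozinc coupling. Indole 12 is brominated at C3 with NBS in THF at −78 °C to 3-bromo-6-(3-methylbut-2-enyl)-1-(triisopropylsilyl)indole F3. Exchange with t-BuLi at −78 °C gives the 3-lithioindole F4, which ZnCl2 converts into the indol-3-ylzinc chloride F5. Negishi coupling of this with bromide 7 (Pd(OAc)2, SPhos, THF, 50 °C), a coupling type that tolerates ketones and aniline N–H bonds, gives 14.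

3. **Step 12.**
 - What may go wrong: CO2 loss may be incomplete, or the unprotected hydroxyindole may darken thermally or oxidatively at the temperature needed.
 - Fallback (from 14, back at 19): no carboxyl group is introduced at all. Aminoketone 14 is formylated with pre-formed acetic formic anhydride in THF at 0 °C to the formanilide F6. The same TiCl3/Zn coupling in refluxing DME then closes indole A with hydrogen at C2 and gives the bis(triisopropylsilyl) derivative of the target F7. TBAF in THF at 0 °C converts this into 19. This variant is held in reserve because the formyl version of the coupling is less thoroughly documented than the oxamate version.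

Further compounds
F1 | step 10 | ethyl N-[2-{2,3,5,6-tetramethoxy-4-[6-(3-methylbut-2-enyl)-1-(triisopropylsilyl)indol-3-yl]benzoyl}-4-(triisopropylsilyloxy)phenyl]glycinate | CCOC(=O)CNc1ccc(O[Si](C(C)C)(C(C)C)C(C)C)cc1C(=O)c1c(OC)c(OC)c(-c2cn([Si](C(C)C)(C(C)C)C(C)C)c3cc(CC=C(C)C)ccc23)c(OC)c1OC
F2 | step 10 | ethyl 3-aryl-3-hydroxy-5-(triisopropylsilyloxy)indoline-2-carboxylate, racemic mixture of diastereomers | CCOC(=O)C1Nc2ccc(O[Si](C(C)C)(C(C)C)C(C)C)cc2C1(O)c1c(OC)c(OC)c(-c2cn([Si](C(C)C)(C(C)C)C(C)C)c3cc(CC=C(C)C)ccc23)c(OC)c1OC
F3 | step 8 | 3-bromo-6-(3-methylbut-2-enyl)-1-(triisopropylsilyl)indole | CC(C)=CCc1ccc2c(Br)cn([Si](C(C)C)(C(C)C)C(C)C)c2c1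
F4 | step 8 | 3-lithio-6-(3-methylbut-2-enyl)-1-(triisopropylsilyl)indole | CC(C)=CCc1ccc2c([Li])cn([Si](C(C)C)(C(C)C)C(C)C)c2c1
F5 | step 8 | [6-(3-methylbut-2-enyl)-1-(triisopropylsilyl)indol-3-yl]zinc chloride | CC(C)=CCc1ccc2c([Zn]Cl)cn([Si](C(C)C)(C(C)C)C(C)C)c2c1
F6 | step 12 | N-[2-{2,3,5,6-tetramethoxy-4-[6-(3-methylbut-2-enyl)-1-(triisopropylsilyl)indol-3-yl]benzoyl}-4-(triisopropylsilyloxy)phenyl]formamide | O=CNc1ccc(O[Si](C(C)C)(C(C)C)C(C)C)cc1C(=O)c1c(OC)c(OC)c(-c2cn([Si](C(C)C)(C(C)C)C(C)C)c3cc(CC=C(C)C)ccc23)c(OC)c1OC
F7 | step 12 | O,N-bis(triisopropylsilyl) derivative of the target | COc1c(OC)c(-c2c[nH]c3ccc(O[Si](C(C)C)(C(C)C)C(C)C)cc23)c(OC)c(OC)c1-c1cn([Si](C(C)C)(C(C)C)C(C)C)c2cc(CC=C(C)C)ccc12
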